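Retrosynthesis, late cuts: the isovalerate, the acetonide, C8=C14 (methylenation of a C8 ketone) and the 9α,10α-diol (osmylation of C9=C10). C9=C10 and C8=O derive from a C10 ketone, and the C6 carbinol from a C6 ketone.
Central cut: the C6/C10 1,4-diketone is the glycol-fission product of a cyclobutane-1,2-diol. Re-joining C6–C10 and then cutting C5–C6 and C1–C10 together ([2+2] retron) leaves 3-methylcyclopent-2-enone and 1,2-bis(trimethylsilyloxy)cyclopentene.
Enabling feature: in the seven-membered ring both carbons that flank the ring-fusion bond C1–C5 carry oxygen (O–C6–C5–C1–C10–O). C4, next to C5 in the five-membered ring, also carries oxygen and can serve as the enone carbonyl (chromophore).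
Forward order: bought cyclopentenone ring, then the photochemical 5-4-5 tricycle (temporary C6–C10 bond, temporary ring C6–C10), then the C4 carbinol, then fission to the 5-7 skeleton, then work at C6 and at C8–C10.
Stereochemistry: C1 comes from the catalyst-controlled enone face in the photocycloaddition. The rest follows by relay: C4 (O2 capture on the convex face), C5 (equilibration), C6 (hydroxyl-directed hydride), C9/C10 (osmylation anti to C15).

Key step: step 2

Remark: carotane (daucane) numbering is used. C1 is the quaternary ring-fusion carbon (bears C15H3), followed by C2, C3, C4 (OH, iPr), C5 (ring-fusion CH), C6 (ester), C7, C8 (=C14H2), C9 and C10. β is the face of C15, and "14-nor" marks compounds that still lack C14.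

Step 1
Reactants: 1 dimethyl glutarate
Product: 2 1,2-bis(trimethylsilyloxy)cyclopent-1-ene
Conditions: Na (4.4 equiv), TMSCl (4.5 equiv), toluene, reflux
Reagents that add atoms: chlorotrimethylsilane C[Si](C)(C)Cl
Why: Acyloin condensation in the Rühlmann modification: sodium couples the two ester carbonyls to the five-membered enediolate, which TMSCl traps before Dieckmann-type side reactions, and no stereocentre is formed.

Step 2
Reactants: 2 1,2-bis(trimethylsilyloxy)cyclopent-1-ene; 3 3-methylcyclopent-2-en-1-one
Product: 4 cis-anti-cis 6-methyl-1,7-bis(trimethylsilyloxy)tricyclo[5.3.0.0^2,6]decan-3-one (cyclobutane C1–C5–C6–C10; C4 ketone; C15H3, H5, C7 and C9 on one cyclobutane face, both OTMS groups, C2 and C4 on the other)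
Conditions: 2 (5 equiv), prolinol-derived B-aryl oxazaborolidine·AlBr3 (50 mol %, antipode chosen so that 2 adds to the enone face that becomes α), hν (366 nm), CH2Cl2, −75 °C
Reagents that add atoms: none
Why: Proposed new method: binding of the chiral Lewis acid to the C4 carbonyl red-shifts the enone ππ* band so that only bound 3 is excited at 366 nm, its triplet attacks the electron-rich C6=C10 bond of 2, and the 1,4-diradical closes after spin inversion, so C5–C6 and C1–C10 arise in one photochemical event. The closest known reaction types are the uncatalysed [2+2] photocycloaddition of cyclopent-2-enones to 1,2-bis(silyloxy)cycloalkenes (racemic) and the oxazaborolidine–AlBr3-catalysed enantioselective intermolecular [2+2] of cyclic enones such as 3-methylcyclohex-2-enone with simple alkenes; pairing a five-membered enone with an enediol bis-silyl ether under the chiral Lewis acid is new. The only ring closed is the cyclobutane C1–C5–C6–C10, by radical–radical combination of the 1,4-diradical (formal [2π+2π]), which creates the 5-4-5 skeleton. C1/C5 must be cis because a trans-bicyclo[3.2.0] unit cannot persist, C6/C10 are cis because they sit in the ring of 2, the anti arrangement follows from repulsion between the two five-membered rings, and the absolute sense at C1 follows from the catalyst aryl groups shielding one enone face. No regiochemical question arises because the two alkene carbons of Cs-symmetric 2 are equivalent, the dark Mukaiyama–Michael pathway should be slow at −75 °C because it would join two fully substituted carbons, and the excess of 2 suppresses enone dimerisation.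

Step 3
Reactants: 4 tricyclic ketone
Product: 5 6-methyl-1,7-bis(trimethylsilyloxy)tricyclo[5.3.0.0^2,6]dec-3-en-3-yl triflate (C3=C4 enol triflate)
Conditions: KHMDS (1.1 equiv), THF, −78 °C; PhNTf2, −78 to 0 °C
Reagents that add atoms: N-phenylbis(trifluoromethanesulfonimide) O=S(=O)(N(c1ccccc1)S(=O)(=O)C(F)(F)F)C(F)(F)F
Why: Kinetic enolisation and O-sulfonylation: only C3–H2 is deprotonated, because an enolate towards C5 would place a double bond at the cyclobutane ring fusion, and the existing stereocentres are untouched.

Step 4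
Reactants: 5 enol triflate
Product: 6 3-isopropyl-6-methyl-1,7-bis(trimethylsilyloxy)tricyclo[5.3.0.0^2,6]dec-3-ene (C3=C4, isopropyl on C4)
Conditions: i-PrMgCl (1.5 equiv), Fe(acac)3 (5 mol %), THF/NMP, −30 °C
Reagents that add atoms: isopropylmagnesium chloride CC(C)[Mg]Cl
Why: Iron-catalysed Kumada-type cross-coupling of an alkenyl triflate with a secondary alkyl Grignard reagent replaces OTf by isopropyl at low temperature without moving the double bond or touching the silyl ethers.

Step 5
Reactants: 6 isopropyl alkene
Product: 8 3-isopropyl-6-methyltricyclo[5.3.0.0^2,6]decane-1,3,7-triol (C4–OH on the face of C15H3 and H5), via tertiary alcohol bis-silyl ether 7 (not isolated)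
Conditions: Mn(dpm)3 (10 mol %), PhSiH3 (2.5 equiv), O2 (1 atm), i-PrOH/CH2Cl2, 0 °C; then K2CO3 (cat.), MeOH, rt
Reagents that add atoms: dioxygen O=O
Why: Mukaiyama hydration (metal-hydride hydrogen-atom transfer): H adds to C3 and the tertiary C4 radical is captured by O2 on the convex face of the bicyclo[3.2.0] unit, away from the cyclobutane and the C6–OTMS group, which sets C4 (OH β, isopropyl α), and methanolysis then frees the two cyclobutanols.

Step 6
Reactants: 8 triol
Product: 10 trans-fused (5α-H) 4β-hydroxy-14-norcarotane-6,10-dione, via cis-fused diketone 9 (not isolated)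
Conditions: Pb(OAc)4 (1.1 equiv), CH2Cl2, 0 °C; then DBU (0.2 equiv), CH2Cl2, rt
Reagents that add atoms: none
Why: Criegee glycol cleavage cuts the temporary C6–C10 bond with release of ring strain and opens the seven-membered ring, and equilibration through the C6 enol should invert C5, because 9 holds C10, C6 and the isopropyl group all on the α face of the cyclopentane whereas 10 alternates them and gains a C4–OH···O=C6 hydrogen bond.

Step 7
Reactants: 10 trans-fused hydroxy diketone
Product: 11 4β,6α-dihydroxy-14-norcarotan-10-one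
Conditions: Me4NBH(OAc)3 (3 equiv), MeCN/AcOH, −20 °C
Reagents that add atoms: none
Why: Evans–Saksena reduction: ligand exchange at C4–OH and intramolecular hydride delivery through a chair six-membered transition state to the β face of C6=O gives the 1,3-anti diol (6α-OH), while the neopentyl C10 ketone has no hydroxyl within reach and is left alone.

Step 8
Reactants: 11 diol ketone
Product: 12 4β-hydroxy-6α-(3-methylbutanoyloxy)-14-norcarotan-10-one
Conditions: isovaleric anhydride (1.5 equiv), DMAP (cat.), pyridine, CH2Cl2, rt
Reagents that add atoms: isovaleric anhydride CC(C)CC(=O)OC(=O)CC(C)C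
Why: DMAP-catalysed acylation takes the secondary C6–OH, whereas the tertiary C4–OH is too hindered to react.

Step 9
Reactants: 12 keto ester
Product: 13 4β-hydroxy-6α-(3-methylbutanoyloxy)-14-norcarot-9-en-10-yl triflate
Conditions: KHMDS (2.2 equiv), THF, −78 °C; Comins' reagent (1.2 equiv), −78 °C
Reagents that add atoms: N-(5-chloropyridin-2-yl)bis(trifluoromethanesulfonimide) FC(F)(F)S(=O)(=O)N(c1ccc(Cl)cn1)S(=O)(=O)C(F)(F)F
Why: Enolisation and O-triflation: C1 is quaternary, so the C10 ketone can enolise only towards C9, the ketone is more acidic than the ester, and the second equivalent of base merely holds C4–OH as its alkoxide.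

Step 10
Reactants: 13 enol triflate
Product: 14 6α-(3-methylbutanoyloxy)-14-norcarot-9-en-4β-ol
Conditions: Pd(OAc)2 (5 mol %), PPh3, HCO2H, Et3N, DMF, 60 °C
Reagents that add atoms: none
Why: Palladium-catalysed formate reduction of an alkenyl triflate (oxidative addition, decarboxylation of formate, reductive elimination) places the cis alkene at C9=C10 and removes the helper oxygen at C10.

Step 11
Reactants: 14 alkene
Product: 15 4β-hydroxy-6α-(3-methylbutanoyloxy)-14-norcarot-9-en-8-one
Conditions: Mn(OAc)3·2H2O (10 mol %), t-BuOOH (5 equiv, decane), 3 Å MS, EtOAc, rt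
Reagents that add atoms: tert-butyl hydroperoxide CC(C)(C)OO
Why: Radical allylic oxidation under base-free conditions: C1 is quaternary, so the only allylic C–H bonds are at C8, and the allyl radical should take up oxygen at its less hindered terminus C8 to give the C8 enone.

Step 12
Reactants: 15 enone
Product: 16 4β,9α,10α-trihydroxy-6α-(3-methylbutanoyloxy)-14-norcarotan-8-one
Conditions: OsO4 (5 mol %), NMO (1.5 equiv), citric acid, t-BuOH/H2O, rt
Reagents that add atoms: N-methylmorpholine N-oxide C[N+]1([O-])CCOCC1; water O
Why: Upjohn dihydroxylation: suprafacial addition of OsO4 to the face opposite the axial C15 methyl on the neighbouring C1 sets C9 and C10 together as the 9α,10α-cis-diol, the result that hydride reduction of a C9 or C10 ketone from the open α face could not give.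

Step 13
Reactants: 16 keto triol
Product: 17 9α,10α-O-isopropylidene derivative of 16
Conditions: Me2C(OMe)2, PPTS (cat.), CH2Cl2, rt
Reagents that add atoms: 2,2-dimethoxypropane COC(C)(C)OC
Why: Acid-catalysed transketalisation closes the five-membered dioxolane on the cis-1,2-diol in preference to any ring that involves the tertiary C4–OH.

Step 14
Reactants: 17 acetonide ketone
Product: 18 9α,10α-O-isopropylidene-6α-(3-methylbutanoyloxy)carot-8(14)-ene-4β,9α,10α-triol
Conditions: Cp2TiMe2 (3 equiv), toluene, 65 °C, dark
Reagents that add atoms: dimethyltitanocene C[Ti](C)(C1C=CC=C1)C1C=CC=C1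
Why: Petasis methylenation through Cp2Ti=CH2 is non-basic, so the ketone with a β-acyloxy group at C6 and an α-alkoxy group at C9 is not driven to elimination, and the ketone reacts faster than the ester.

Step 15
Reactants: 18 acetonide
Product: 19 6α-(3-methylbutanoyloxy)carot-8(14)-ene-4β,9α,10α-triol (target)
Conditions: AcOH/H2O (4:1), 40 °C
Reagents that add atoms: none
Why: Mild acid hydrolysis of the dioxolane frees the 9,10-diol without touching the ester, the exocyclic alkene or any stereocentre.

Compound list
1 | dimethyl glutarate | COC(=O)CCCC(=O)OC | starting material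
2 | 1,2-bis(trimethylsilyloxy)cyclopent-1-ene | C[Si](C)(C)OC1=C(O[Si](C)(C)C)CCC1 | intermediate
3 | 3-methylcyclopent-2-en-1-one | CC1=CC(=O)CC1 | starting material
4 | cis-anti-cis 6-methyl-1,7-bis(trimethylsilyloxy)tricyclo[5.3.0.0^2,6]decan-3-one | O=C1CC[C@@]2(C)[C@@H]1[C@]3(O[Si](C)(C)C)CCC[C@]23O[Si](C)(C)C | intermediate
5 | C3=C4 enol triflate of 4 | FC(F)(F)S(=O)(=O)OC1=CC[C@@]2(C)[C@@H]1[C@]3(O[Si](C)(C)C)CCC[C@]23O[Si](C)(C)C | intermediate
6 | 3-isopropyl-6-methyl-1,7-bis(trimethylsilyloxy)tricyclo[5.3.0.0^2,6]dec-3-ene | CC(C)C1=CC[C@@]2(C)[C@@H]1[C@]3(O[Si](C)(C)C)CCC[C@]23O[Si](C)(C)C | intermediate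
7 | 3-isopropyl-6-methyl-1,7-bis(trimethylsilyloxy)tricyclo[5.3.0.0^2,6]decan-3-ol (OH cis to C15H3 and H5) | CC(C)[C@]1(O)CC[C@@]2(C)[C@@H]1[C@]3(O[Si](C)(C)C)CCC[C@]23O[Si](C)(C)C | intermediate
8 | 3-isopropyl-6-methyltricyclo[5.3.0.0^2,6]decane-1,3,7-triol | CC(C)[C@]1(O)CC[C@@]2(C)[C@@H]1[C@]3(O)CCC[C@]23O | intermediate
9 | cis-fused (5β-H) 4β-hydroxy-14-norcarotane-6,10-dione | C1CC(=O)[C@H]2[C@](C)(CC[C@@]2(O)C(C)C)C(=O)C1 | intermediate
10 | trans-fused (5α-H) 4β-hydroxy-14-norcarotane-6,10-dione | C1CC(=O)[C@@H]2[C@](C)(CC[C@@]2(O)C(C)C)C(=O)C1 | intermediate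
11 | 4β,6α-dihydroxy-14-norcarotan-10-one | C1C[C@H](O)[C@@H]2[C@](C)(CC[C@@]2(O)C(C)C)C(=O)C1 | intermediate
12 | 4β-hydroxy-6α-(3-methylbutanoyloxy)-14-norcarotan-10-one | C1C[C@H](OC(=O)CC(C)C)[C@@H]2[C@](C)(CC[C@@]2(O)C(C)C)C(=O)C1 | intermediate
13 | 4β-hydroxy-6α-(3-methylbutanoyloxy)-14-norcarot-9-en-10-yl triflate | C1C[C@H](OC(=O)CC(C)C)[C@@H]2[C@](C)(CC[C@@]2(O)C(C)C)C(OS(=O)(=O)C(F)(F)F)=C1 | intermediate
14 | 6α-(3-methylbutanoyloxy)-14-norcarot-9-en-4β-ol | C1C[C@H](OC(=O)CC(C)C)[C@@H]2[C@](C)(CC[C@@]2(O)C(C)C)C=C1 | intermediate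
15 | 4β-hydroxy-6α-(3-methylbutanoyloxy)-14-norcarot-9-en-8-one | O=C1C[C@H](OC(=O)CC(C)C)[C@@H]2[C@](C)(CC[C@@]2(O)C(C)C)C=C1 | intermediate
16 | 4β,9α,10α-trihydroxy-6α-(3-methylbutanoyloxy)-14-norcarotan-8-one | O=C1C[C@H](OC(=O)CC(C)C)[C@@H]2[C@](C)(CC[C@@]2(O)C(C)C)[C@H](O)[C@@H]1O | intermediate
17 | 9α,10α-acetonide of 16 | O=C1C[C@H](OC(=O)CC(C)C)[C@@H]2[C@](C)(CC[C@@]2(O)C(C)C)[C@@H]3OC(C)(C)O[C@H]13 | intermediate
18 | 9α,10α-acetonide of the target | C=C1C[C@H](OC(=O)CC(C)C)[C@@H]2[C@](C)(CC[C@@]2(O)C(C)C)[C@@H]3OC(C)(C)O[C@H]13 | intermediate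
19 | 6α-(3-methylbutanoyloxy)carot-8(14)-ene-4β,9α,10α-triol | C=C1C[C@H](OC(=O)CC(C)C)[C@@H]2[C@](C)(CC[C@@]2(O)C(C)C)[C@H](O)[C@@H]1O | target

Total step count: 15. Longest linear sequence: 15 steps (from 1).

Steps most likely to fail

Step 2. The Lewis acid may strip or activate the silyl enol ether in the dark (desilylation, Mukaiyama–Michael addition), or it may discriminate poorly between the faces of the five-membered enone. The fallback uses known chemistry and sets out from 2 and 3. Irradiation through Pyrex without Lewis acid (hexane, 0 °C) gives 4 together with its mirror image ent-ketone F1. NaBH4 (EtOH, 0 °C) attacks the convex face and gives the concave-face alcohol F2 together with its mirror image ent-alcohol F3. A lipase with vinyl acetate acylates one antipode only (drawn for F3, which gives the ent-acetate F4). After chromatographic separation, Dess–Martin oxidation of F2 comes back to the route at 4.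

Step 5. The C4 radical is a cyclobutylcarbinyl radical and may open the four-membered ring before O2 capture, or O2 may be captured with poor facial selectivity. The fallback replaces the radical process by an ionic one and sets out from 6. Epoxidation with dimethyldioxirane on the convex face gives the C3–C4 epoxide F5. LiEt3BH then delivers hydride to the less substituted C3 with retention of the C4–O bond, which comes back to the route at 7, and methanolysis as in step 5 gives 8.

Step 11. The allyl radical may be oxygenated at the wrong terminus (C10), or the oxidation may be unselective next to the tertiary C–H bonds. The fallback avoids C–H oxidation and steps 9 to 11 altogether and sets out from 12. IBX dehydrogenation gives the C8=C9 enone F6. Nucleophilic epoxidation (t-BuOOH, DBU) gives the epoxy ketone F7. Wharton transposition (N2H4·H2O, AcOH, MeOH) moves the functionality and gives the C8 allylic alcohol F8 with C9=C10 in place. The configuration at C8 is without consequence, because MnO2 oxidation comes back to the route at 15.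

Further compounds
F1 | step 2 | ent-ketone (mirror image of 4) | O=C1CC[C@]2(C)[C@H]1[C@@]3(O[Si](C)(C)C)CCC[C@@]23O[Si](C)(C)C
F2 | step 2 | concave-face alcohol (C4–OH cis to the cyclobutane, series of 4) | O[C@@H]1CC[C@@]2(C)[C@@H]1[C@]3(O[Si](C)(C)C)CCC[C@]23O[Si](C)(C)C
F3 | step 2 | ent-alcohol (mirror image of F2) | O[C@H]1CC[C@]2(C)[C@H]1[C@@]3(O[Si](C)(C)C)CCC[C@@]23O[Si](C)(C)C
F4 | step 2 | ent-acetate (acetate of F3) | CC(=O)O[C@H]1CC[C@]2(C)[C@H]1[C@@]3(O[Si](C)(C)C)CCC[C@@]23O[Si](C)(C)C
F5 | step 5 | C3–C4 epoxide of 6 (oxygen on the convex face) | CC(C)[C@]12O[C@H]1C[C@@]3(C)[C@@H]2[C@]4(O[Si](C)(C)C)CCC[C@]34O[Si](C)(C)C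
F6 | step 11 | 4β-hydroxy-6α-(3-methylbutanoyloxy)-14-norcarot-8-en-10-one | C=1C[C@H](OC(=O)CC(C)C)[C@@H]2[C@](C)(CC[C@@]2(O)C(C)C)C(=O)C=1
F7 | step 11 | 8α,9α-epoxy-4β-hydroxy-6α-(3-methylbutanoyloxy)-14-norcarotan-10-one | O1[C@@H]2C[C@H](OC(=O)CC(C)C)[C@@H]3[C@](C)(CC[C@@]3(O)C(C)C)C(=O)[C@H]12
F8 | step 11 | 6α-(3-methylbutanoyloxy)-14-norcarot-9-ene-4β,8α-diol | O[C@@H]1C[C@H](OC(=O)CC(C)C)[C@@H]2[C@](C)(CC[C@@]2(O)C(C)C)C=C1
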